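**Plan**
1. Enabling feature: the ring of 2,5-dihydroxy-3-henicosyl-6-methyl-1,4-benzoquinone (C1, C4 carbonyls; C2, C5 hydroxyls; C3 chain; C6 methyl) is the bis-enol of a cyclohexane-1,2,4,5-tetraone. C3 and C6 each lie between two carbonyl carbons, and C1/C2 and C4/C5 are oxalyl-type 1,2-dicarbonyl pairs, so the ring can be closed by a Claisen C-acylation at the final oxidation level.
2. Cuts, in retrosynthetic order: ring bond C3–C4 (Dieckmann) to open-chain ethyl 3-methyl-2,4,5-trioxoheptacosanoate; C5–C6 (crossed Claisen, diethyl oxalate supplies C4 and C5); then C1–C2 and C2–C3 at a 1,3-dithiane carbon that stands for C2.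
3. Forward: 1,3-dithiane is alkylated with 1-bromodocosane (whose C1 becomes ring C3), acylated with a propionyl unit (C1, C6 and the methyl), oxalylated at its only enolisable CH2, unmasked and cyclised.
4. Helper: the dithiane carries C2 as an acyl anion and keeps the chain CH2 non-acidic until the oxalyl ester is in place; it is removed just before ring closure.
5. Stereochemistry: the target is achiral. The one stereocentre met on the way (the methyl-bearing carbon of the open chain) is enolisable and vanishes on ring closure.

Key step: step 5

Remark: the quinone is drawn as one of two degenerate bis-enol tautomers, so the two ring bonds flanking the chain-bearing carbon are chemically equivalent; the side chain is taken as unbranched henicosyl (21 carbons).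

**Route**

Step 1
Reactants: 1 1,3-dithiane; 2 1-bromodocosane
Product: 4 2-docosyl-1,3-dithiane, via 2-lithio-1,3-dithiane 3 (not isolated)
Conditions: n-BuLi, THF, −30 °C; then 2, −30 °C → rt
Reagents that add atoms: none
Why: Corey–Seebach alkylation, in which the sulfur-stabilised carbanion 3 displaces bromide from the unhindered primary bromide 2 by SN2; no stereocentre is formed.

Step 2
Reactants: 4 2-docosyl-1,3-dithiane; 5 N-methoxy-N-methylpropanamide
Product: 7 1-(2-docosyl-1,3-dithian-2-yl)propan-1-one, via 2-docosyl-2-lithio-1,3-dithiane 6 (not isolated)
Conditions: n-BuLi, THF, −20 °C, 3 h; then 5, −78 → 0 °C; then H2O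
Reagents that add atoms: none
Why: A second Corey–Seebach metalation gives the tertiary carbanion 6, and its acylation by the Weinreb amide (Weinreb ketone synthesis) should stop at the ketone because the chelated tetrahedral intermediate persists until the quench.

Step 3
Reactants: 7 1-(2-docosyl-1,3-dithian-2-yl)propan-1-one; 8 diethyl oxalate
Product: 10 ethyl 4-(2-docosyl-1,3-dithian-2-yl)-3-methyl-2,4-dioxobutanoate, via lithium (Z)-1-(2-docosyl-1,3-dithian-2-yl)prop-1-en-1-olate 9 (not isolated)
Conditions: LiN(SiMe3)2, THF, −78 °C; then 8, −78 °C → rt; then 1 M HCl
Reagents that add atoms: none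
Why: Crossed Claisen condensation, in which the ethyl CH2 is the only enolisable position of 7, so enolate 9 forms regiospecifically and is C-acylated by the non-enolisable diethyl oxalate, the acidic product being held as its lithium salt until work-up; the new stereocentre at C3 is enolisable, forms as a racemate and is lost in step 5.

Step 4
Reactants: 10 ethyl 4-(2-docosyl-1,3-dithian-2-yl)-3-methyl-2,4-dioxobutanoate
Product: 11 ethyl 3-methyl-2,4,5-trioxoheptacosanoate
Conditions: Hg(ClO4)2, CaCO3, THF–H2O, 0 °C → rt; crude product taken on directly
Reagents that add atoms: water, SMILES O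
Why: Dethioketalisation by thiophilic divalent mercury under buffered, non-oxidising conditions should release the 1,2-diketone while sparing the enolised 2,4-dioxo ester, and with it the acidity of the chain CH2 at C6.

Step 5
Reactants: 11 ethyl 3-methyl-2,4,5-trioxoheptacosanoate
Product: 13 2,5-dihydroxy-3-henicosyl-6-methyl-1,4-benzoquinone (the target), via disodium 2-henicosyl-5-methyl-3,6-dioxocyclohexa-1,4-diene-1,4-diolate 12 (not isolated)
Conditions: NaOEt (3 equiv), EtOH–THF, 0 → 60 °C; then 1 M HCl
Reagents that add atoms: none
Why: Ethoxide first removes the 1,3-dicarbonyl proton at C3 of 11 and then a proton of the C6 methylene next to the C5 ketone; the C6 enolate carbon adds to the ester carbonyl C1 and ethoxide is expelled, which is a Dieckmann condensation (intramolecular Claisen C-acylation) that forms the C6–C1 bond and gives the cyclohexane-1,2,4,5-tetraone, whose double deprotonation to the bis-vinylogous carboxylate 12 pulls the preceding equilibria forward. The closest known reaction types are the ring-closing Claisen acylation of a ketone enolate by an oxalyl ester in the preparation of cyclopentane-1,2,4-triones from ketones and diethyl oxalate, and the classical base-mediated condensation of 2-oxo esters to 3,6-dialkyl-2,5-dihydroxy-1,4-benzoquinones. The six-membered ring closes in the 6-(enolendo)-exo-trig mode. No stereocentre is created, since both sp3 ring carbons of the tetraone enolise on the way to 12 and acidification gives the achiral bis-enol 13. The step needs C- over O-acylation, six- over five-membered closure and closure through C6 only: in the dianion the C2 and C4 carbonyls are tied up in the C3 enolate, so the ester C1 is the only electrophile left and C6 the only remaining enolisable carbon, and a lactone formed by O-acylation would be reopened by the matched ethoxide while only the C-acylated ring can reach the doubly stabilised dianion.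

**Compound list**
1 | 1,3-dithiane | C1CSCSC1 | starting material
2 | 1-bromodocosane | CCCCCCCCCCCCCCCCCCCCCCBr | starting material
3 | 2-lithio-1,3-dithiane | [Li]C1SCCCS1 | intermediate
4 | 2-docosyl-1,3-dithiane | CCCCCCCCCCCCCCCCCCCCCCC1SCCCS1 | intermediate
5 | N-methoxy-N-methylpropanamide | CCC(=O)N(C)OC | starting material
6 | 2-docosyl-2-lithio-1,3-dithiane | CCCCCCCCCCCCCCCCCCCCCCC1([Li])SCCCS1 | intermediate
7 | 1-(2-docosyl-1,3-dithian-2-yl)propan-1-one | CCC(=O)C1(CCCCCCCCCCCCCCCCCCCCCC)SCCCS1 | intermediate
8 | diethyl oxalate | CCOC(=O)C(=O)OCC | starting material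
9 | lithium (Z)-1-(2-docosyl-1,3-dithian-2-yl)prop-1-en-1-olate | C/C=C(\[O-])C1(CCCCCCCCCCCCCCCCCCCCCC)SCCCS1.[Li+] | intermediate
10 | ethyl 4-(2-docosyl-1,3-dithian-2-yl)-3-methyl-2,4-dioxobutanoate (racemic, enolisable at C3) | CCOC(=O)C(=O)C(C)C(=O)C1(CCCCCCCCCCCCCCCCCCCCCC)SCCCS1 | intermediate
11 | ethyl 3-methyl-2,4,5-trioxoheptacosanoate (racemic, enolisable at C3) | CCOC(=O)C(=O)C(C)C(=O)C(=O)CCCCCCCCCCCCCCCCCCCCCC | intermediate
12 | disodium 2-henicosyl-5-methyl-3,6-dioxocyclohexa-1,4-diene-1,4-diolate | CCCCCCCCCCCCCCCCCCCCCC1=C([O-])C(=O)C(C)=C([O-])C1=O.[Na+].[Na+] | intermediate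
13 | 2,5-dihydroxy-3-henicosyl-6-methyl-1,4-benzoquinone | CCCCCCCCCCCCCCCCCCCCCC1=C(O)C(=O)C(C)=C(O)C1=O | target

**Step count**
Total steps: 5. Longest linear sequence: 5 steps (1 → 4 → 7 → 10 → 11 → 13).

**Steps most likely to fail**

Step 5 (ring closure). What may go wrong: retro-Claisen scission of the open chain by ethoxide at the C3–C4 bond may compete with ring closure, and the two 2-oxo ester fragments may then recondense without control and scramble the side chains. Fallback: the ring synthesis is abandoned and a preformed dihydroxyquinone is alkylated by decarboxylative radical coupling with diacyl peroxides. It sets out from 2. Oxidation of 2 with NaNO2 and AcOH in DMSO should give docosanoic acid F1. DCC and H2O2 should convert it into didocosanoyl peroxide F2. Thermolysis of F2 in AcOH at 95 °C with commercial 2,5-dihydroxy-1,4-benzoquinone should give 2,5-dihydroxy-3-henicosyl-1,4-benzoquinone F3, the henicosyl radical formed by loss of CO2 adding to a free ring position. A second radical alkylation of the last free ring position of F3 with diacetyl peroxide in AcOH (dilute solution) should give 13, where the fallback comes back to the route.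

Step 4 (unmasking). What may go wrong: the mercury salt may complex or C-mercurate the enolised 1,3-dicarbonyl unit, and the vicinal polycarbonyl chain may hydrate or cleave as it is set free. Fallback: the dithiane is removed before the oxalyl unit is present. It sets out from 7. The same Hg(ClO4)2/CaCO3 hydrolysis applied to 7, which has no enolised dicarbonyl unit, should give hexacosane-3,4-dione F4. F4 is then condensed with diethyl oxalate 8 and NaOEt in EtOH–THF in a double Claisen annulation and acidified to give 13, where the fallback comes back to the route. Regiocontrol of the first acylation is not needed here, because the enolate of 11 and that of its regioisomer ethyl 3-henicosyl-2,4,5-trioxoheptanoate F5 close to the same tetraone.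

Step 2 (acylation of the dithiane anion). What may go wrong: proton transfer from the enolisable Weinreb amide to the hindered tertiary carbanion 6 may outrun addition and return 4. Fallback: acylation is replaced by carbonyl addition and oxidation. It sets out from 4. Carbanion 6 is generated as before and added to propanal at −78 °C to give 1-(2-docosyl-1,3-dithian-2-yl)propan-1-ol F6 (racemic). Swern oxidation ((COCl)2, DMSO, Et3N), which tolerates the dithiane, should give 7, where the fallback comes back to the route.

**Further compounds**
F1 | step 5 | docosanoic acid | CCCCCCCCCCCCCCCCCCCCCC(=O)O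
F2 | step 5 | didocosanoyl peroxide | CCCCCCCCCCCCCCCCCCCCCC(=O)OOC(=O)CCCCCCCCCCCCCCCCCCCCC
F3 | step 5 | 2,5-dihydroxy-3-henicosyl-1,4-benzoquinone | CCCCCCCCCCCCCCCCCCCCCC1=C(O)C(=O)C=C(O)C1=O
F4 | step 4 | hexacosane-3,4-dione | CCC(=O)C(=O)CCCCCCCCCCCCCCCCCCCCCC
F5 | step 4 | ethyl 3-henicosyl-2,4,5-trioxoheptanoate | CCOC(=O)C(=O)C(CCCCCCCCCCCCCCCCCCCCC)C(=O)C(=O)CC
F6 | step 2 | 1-(2-docosyl-1,3-dithian-2-yl)propan-1-ol | CCC(O)C1(CCCCCCCCCCCCCCCCCCCCCC)SCCCS1
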